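Which flask ends lowest, and how low, is the question I can answer most cheaply, so I begin there.

1. the flasks put in order of amount of target, in percent of the substrate charged, best first, at 20 min (beta / eta / epsilon / alpha / gamma)
2. the amount of target, in percent of the substrate charged of the flask you put first, at 20 min
3. the amount of target, in percent of the substrate charged of the flask you put last, at 20 min

| flask | substrate | partner | remark | time |
|---|---|---|---|---|
| summer | 0.097 M | 0.116 M (in portions, 4) | run made earlier; portions every 6.0 s |  |
| autumn | 0.26 M | 0.116 M (in portions, 4) | run made earlier; portions every 6.0 s |  |
| midnight | 0.11 M | 0.072 M (in portions, 4) | run made earlier; portions every 6.0 s |  |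
| beta | 0.20 M | 0.0300 M (in portions, 4) | the portions of partner follow each other after 2.0 s, the first at the start | 20 min |
| eta | 0.11 M | 0.0600 M (in portions, 4) | the portions of partner follow each other after 20 s, the first at the start | 20 min |
| epsilon | 0.11 M | 0.250 M (in portions, 4) | the portions of partner follow each other after 25 s, the first at the start | 20 min |
| alpha | 0.080 M | 0.0400 M (in portions, 4) | the portions of partner follow each other after 6.0 s, the first at the start | 20 min |
| gamma | 0.11 M | 0.116 M (in portions, 4) | the portions of partner follow each other after 6.0 s, the first at the start | 20 min |

- summer (time / min: target / %, substrate / %): 2.50: 23.6, 32.4; 8.00: 66.9, 2.7; 12.0: 77.8, 0.3; 20.0: 88.2, 0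
- autumn (time / min: target / %, substrate / %): 5.00: 34.1, 10.0; 10.0: 43.0, 1.2; 15.0: 43.3, 0.1; 20.0: 44.4, 0
- midnight (time / min: target / %, substrate / %): 5.00: 33.2, 12.3; 10.0: 50.4, 1.2; 15.0: 59.2, 0; 20.0: 61.6, 0

(each reading ± 1 percentage point)

I write the balance of partner, the limiting reagent in beta since its charge is 0.0300 M against 0.20 M of substrate. The autumn run suggests that each target takes one partner: its last reading, 44.4%, is 0.115 M of target against 0.116 M of partner charged. Then [partner] + [target] stays at the charge, which bounds beta from above at 15.0% of the substrate charged. I carry this ratio of partner charge to substrate charge as the partner ceiling. Eta has 54.5% and alpha 50.0%, both higher, so I put beta last. Gamma and epsilon hold more partner than substrate, and I put epsilon first for its larger charge.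

For a bound from below I assume that beta, with more substrate and less partner than midnight, uses its partner at least as fully as midnight does. Midnight used 94.1% of its partner, which puts beta at 14.1% or more. That floor is a reading and carries the scatter of 1 percentage point.

The forecast gives epsilon > gamma > eta > alpha > beta, with 98% at the top and 15% at the bottom, on the ground that “When partner is limiting, final target approaches the partner charge”. Its low stands at the upper edge of my bracket.

The flask gives epsilon > gamma > eta > alpha > beta, with 99.1% first and 15.0% last.

    substrate → intermediate (k = 0.00750 s⁻¹)
    partner + intermediate → target (k = 0.0490 M⁻¹ s⁻¹)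
    2 intermediate → homo product (k = 0.00150 M⁻¹ s⁻¹)

In beta at 1.54 min, partner has a half-life of 2.5 min by the making of target, far shorter than the 20 min allowed. At that moment intermediate goes to target 4.2 times as fast as to homo product. Partner stands at 0.066% of its charge at 20.0 min, and the target of beta lies on its ceiling of 15.0%. The neighbour of beta with 0.12 M of substrate has a ceiling of 25.0%, and it holds 24.7% of target with 1.3% of its partner left.

All runs stem from a simulated flask for an exercise.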